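**Plan**
Retrosynthesis: the pyrrole ring is opened by cutting N1–C2 and C3–SMe together, leaving an ortho-amino aryl alkynyl sulfide and a MeS+ donor. The alkynyl sulfide is then cut at C(sp)–S and the arylalkyne at C(aryl)–C(sp), back to an ortho-iodoaniline and on to 3,4,5-tribromoaniline.
Feature used: C2 and C3 of the pyrrole ring both carry SMe, so the C2–C3 unit can be an alkyne that already bears the C2 sulfur; that sulfur directs MeS+ to C3 and N1 to C2.
Forward: the benzene ring is bought with its three bromines; ortho-iodination, Sonogashira coupling, desilylation and copper-catalysed sulfenylation join the two-carbon chain and the first sulfur.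
The pyrrole ring, the only ring made, closes last by sulfenium-triggered 5-endo-dig aminocyclisation, which gives the target directly.
Stereochemistry: the target has no stereocentre, axis or stereogenic double bond, so nothing has to be set.

Key step: step 5

Remark: the target is achiral (planar indole), so "single enantiomer" is taken to mean the single constitution given, with Br on C4, C5, C6 and SMe on C2 and C3.

**Step 1**
Reactants: 1 3,4,5-tribromoaniline
Product: 2 3,4,5-tribromo-2-iodoaniline
Conditions: NIS (1.0 equiv), DMF, 0 °C → rt, dark
Reagents that add atoms: N-iodosuccinimide, O=C1CCC(=O)N1I
Why: Electrophilic aromatic iodination; the amino group directs ortho/para, the para position is blocked by Br, the two ortho positions are equivalent by symmetry, and one equivalent of NIS should stop at the mono-iodide.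

**Step 2**
Reactants: 2 3,4,5-tribromo-2-iodoaniline; 3 ethynyltrimethylsilane
Product: 4 3,4,5-tribromo-2-[(trimethylsilyl)ethynyl]aniline
Conditions: PdCl2(PPh3)2 (cat.), CuI (cat.), Et3N, THF, rt, Ar
Reagents that add atoms: none
Why: Sonogashira coupling; at room temperature oxidative addition into C–I is much faster than into C–Br, as in the selective couplings of 3-bromo-2-iodoanilines, and the free amine is tolerated.

**Step 3**
Reactants: 4 3,4,5-tribromo-2-[(trimethylsilyl)ethynyl]aniline
Product: 5 3,4,5-tribromo-2-ethynylaniline
Conditions: K2CO3 (cat.), MeOH/THF, rt
Reagents that add atoms: none
Why: Base-catalysed methanolysis of the C(sp)–Si bond (protodesilylation); the aryl bromides and the amine are untouched.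

**Step 4**
Reactants: 5 3,4,5-tribromo-2-ethynylaniline; 6 S-methyl methanethiosulfonate
Product: 7 3,4,5-tribromo-2-[(methylsulfanyl)ethynyl]aniline
Conditions: CuI (5 mol%), Xantphos (5 mol%), K2CO3 (1.5 equiv), DMSO, rt, Ar
Reagents that add atoms: none
Why: Copper-catalysed sulfenylation of a terminal alkyne with a thiosulfonate; the copper acetylide attacks the sulfenyl sulfur and expels methanesulfinate, the electron-poor amine should not compete, and exclusion of air suppresses Glaser coupling.

**Step 5**
Reactants: 7 3,4,5-tribromo-2-[(methylsulfanyl)ethynyl]aniline; 8 dimethyl(methylsulfanyl)sulfonium tetrafluoroborate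
Product: 9 4,5,6-tribromo-2,3-bis(methylsulfanyl)-1H-indole
Conditions: 8 (1.05 equiv), NaHCO3 (2 equiv), CH2Cl2/MeCN, 0 °C → rt, Ar
Reagents that add atoms: none
Why: The sulfonium salt 8 transfers MeS+ to the triple bond of 7; donation from the alkyne-bound sulfur makes the aryl-bound carbon the nucleophilic terminus, so the new sulfur ends there (C3–S) and the thiirenium ion formed carries its positive charge mainly on the sulfur-bearing carbon (thioketenium character). The ortho amino group opens this ion at that carbon, anti to the entering sulfur, closing the pyrrole ring in a 5-endo-dig mode (N1–C2), and hydrogencarbonate removes the N–H proton to give the aromatic indole. The closest known reaction type is the electrophilic sulfenyl-cyclisation of 2-alkynylanilines to 3-sulfanylindoles, together with sulfonium-salt cyclisations of ortho-alkynyl anisoles and thioanisoles and electrophilic cyclisations of chalcogen-substituted alkynes onto ortho heteroatoms. No stereocentre is formed. The step needs MeS on C3 and nitrogen on C2, which the substrate secures twice over: the tether lets nitrogen reach only the distal carbon (the 4-exo alternative is out of reach) and the sulfanyl group polarises the alkyne in the same sense. Chemoselectivity rests on the low nucleophilicity of the tribromo-substituted amine, on one equivalent of 8 and on buffering, which should hold back N-sulfenylation, a second sulfenylation and acid-promoted sulfanyl migration, while the aryl bromides are inert to the electrophile.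

**Compound list**
1 | 3,4,5-tribromoaniline | Nc1cc(Br)c(Br)c(Br)c1 | starting material
2 | 3,4,5-tribromo-2-iodoaniline | Nc1cc(Br)c(Br)c(Br)c1I | intermediate
3 | ethynyltrimethylsilane | C#C[Si](C)(C)C | starting material
4 | 3,4,5-tribromo-2-[(trimethylsilyl)ethynyl]aniline | C[Si](C)(C)C#Cc1c(N)cc(Br)c(Br)c1Br | intermediate
5 | 3,4,5-tribromo-2-ethynylaniline | C#Cc1c(N)cc(Br)c(Br)c1Br | intermediate
6 | S-methyl methanethiosulfonate | CSS(C)(=O)=O | starting material
7 | 3,4,5-tribromo-2-[(methylsulfanyl)ethynyl]aniline | CSC#Cc1c(N)cc(Br)c(Br)c1Br | intermediate
8 | dimethyl(methylsulfanyl)sulfonium tetrafluoroborate | CS[S+](C)C.F[B-](F)(F)F | starting material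
9 | 4,5,6-tribromo-2,3-bis(methylsulfanyl)-1H-indole | CSc1[nH]c2cc(Br)c(Br)c(Br)c2c1SC | target

**Total step count:** 5
**Longest linear sequence:** 5 steps (1 → 2 → 4 → 5 → 7 → 9)

**Steps most likely to fail**

Step 5. Transfer of the sulfenium group to the amine nitrogen, or a stalling reversible transfer to the alkynyl sulfur, may outrun activation of the triple bond. A second sulfenium transfer to the electron-rich product may also erode it. The fallback separates the two bond formations, each by known chemistry. It sets out from 7: gold-catalysed 5-endo-dig hydroamination (NaAuCl4·2H2O cat., EtOH, rt) should close the same N1–C2 bond and give 4,5,6-tribromo-2-(methylsulfanyl)-1H-indole F1. Electrophilic C3-sulfenylation of F1 with dimethyl disulfide and catalytic iodine in DMSO should then install the second sulfur and come back to the route at 9.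

Step 4. Sulfenyl transfer to nitrogen instead of the acetylide carbon, oxidative dimerisation of the copper acetylide, or copper-induced cyclisation of the ethynylaniline may consume 5. The fallback makes the C(sp)–S bond before the aniline is involved. It sets out from 3, which is deprotonated (n-BuLi, THF, −78 °C) and quenched with 6 to give trimethyl[(methylsulfanyl)ethynyl]silane F2. F2 is then coupled with iodide 2 under fluoride-promoted desilylative Sonogashira conditions (PdCl2(PPh3)2, CuI, CsF, Et3N, DMF, rt to 40 °C). Under these, (methylsulfanyl)ethyne F3 is released in the flask and coupled without isolation. The fallback comes back to the route at 7, with 4 and 5 bypassed.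

Step 2. Slow coupling at the C–I bond flanked by NH2 and Br may let copper-mediated dimerisation of the alkyne and palladium insertion into the C–Br bonds compete. The fallback changes the organometallic partner and removes copper and amine base. It sets out from 2, which undergoes Stille coupling with tributyl(ethynyl)stannane (Pd2(dba)3, AsPh3, NMP, rt to 40 °C); fast transmetalation at low temperature should leave the bromides alone. It comes back to the route at 5, so step 3 is no longer needed and no new compound is made.

**Further compounds**
F1 | step 5 | 4,5,6-tribromo-2-(methylsulfanyl)-1H-indole | CSc1cc2c(Br)c(Br)c(Br)cc2[nH]1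
F2 | step 4 | trimethyl[(methylsulfanyl)ethynyl]silane | CSC#C[Si](C)(C)C
F3 | step 4 | (methylsulfanyl)ethyne | CSC#C
F0 | step 2 | none | none
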